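## Retrosynthetic overview

1. Ring A (the methylenecyclohexane) closes last. A Pd–H reductive 1,7-enyne cyclisation makes the C(=CH2)–C(CH3)(CO2H) bond, the exocyclic methylene, the C-methyl group and the free-acid quaternary centre in one step.
2. The enyne comes from C-ethynylation of a 3-tert-alkyl tetronic acid. That acid is made by SN1 union of (R)-5-methyltetronic acid (ring D, Dieckmann from (R)-lactate) with a ring-B allyl cation.
3. Key step: the cation is stored in a bis-lactone made in one operation from a diketo-diester by twofold MeCeCl2 addition and twofold lactonisation. This forms the spiro δ-lactone (ring C) and a sacrificial fused lactone that serves as both leaving group and carboxyl protection.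
4. The diketo-diester comes from 4-acetyl-3-methylcyclohexenone (ring B, from acetylacetone and methyl vinyl ketone) by two site-complementary C–C bond formations on its vinylogous diketonate. The second is asymmetric.
5. Ring order: B, then C plus the temporary lactone (one pot), then D (made separately, joined convergently), then A.

Assumption: the sense of induction of the cinchona phase-transfer catalyst in step 3 cannot be predicted with certainty; the cinchonidine-derived salt is written, and its cinchonine-derived pseudo-enantiomer is used if the sense is opposite.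

## Route

Step 1
Reactants: 1 pentane-2,4-dione; 2 but-3-en-2-one
Product: 4 rac-4-acetyl-3-methylcyclohex-2-en-1-one, via triketone 3 (not isolated)
Conditions: Et3N (5 mol %), neat, 0 °C → rt; then pyrrolidine/AcOH (20 mol % each), toluene, Dean–Stark reflux
Reagents that add atoms: none
Why: Robinson-type annulation (Michael addition, then enamine-mediated intramolecular aldol condensation, the acetylacetone counterpart of the vinyl-ketone route to Hagemann's ester), in which the side-chain methyl ketone condenses onto one acetyl group; the new C-4 centre is irrelevant because it is deprotonated in steps 2 and 3.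

Step 2
Reactants: 4 rac-4-acetyl-3-methylcyclohex-2-en-1-one; 5 methyl 2-(bromomethyl)prop-2-enoate
Product: 6 rac-methyl 2-[(3-acetyl-2-methyl-6-oxocyclohex-1-en-1-yl)methyl]prop-2-enoate
Conditions: KOt-Bu (1.0 equiv), THF/t-BuOH, 0 °C; then 5, 0 °C → rt
Reagents that add atoms: none
Why: Hagemann-ester-type alkylation of a vinylogous β-diketonate, in which the delocalised anion attacks the allylic bromide (SN2 or SN2′, same product) through the less substituted carbon α to the ring ketone (C-2), and tautomerisation restores the conjugated tetrasubstituted enone and the acidic C–H next to the acetyl group, so no lasting stereocentre is made.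

Step 3
Reactants: 6 rac-methyl 2-[(3-acetyl-2-methyl-6-oxocyclohex-1-en-1-yl)methyl]prop-2-enoate; 7 ethyl (Z)-3-iodoprop-2-enoate
Product: 8 ethyl (2Z)-3-[(1R)-1-acetyl-3-[2-(methoxycarbonyl)prop-2-en-1-yl]-2-methyl-4-oxocyclohex-2-en-1-yl]prop-2-enoate
Conditions: N-(9-anthracenylmethyl)-O-allylcinchonidinium bromide (10 mol %), Cs2CO3 (1.5 equiv), toluene/CHCl3, −30 °C
Reagents that add atoms: none
Why: Asymmetric phase-transfer nucleophilic vinylic substitution (addition–elimination, SNV), in which the ion-paired planar dienolate, with C-2 now blocked, attacks the β-carbon of the iodoacrylate through the carbon α to the acetyl group, iodide leaves faster than C–C rotation so the Z geometry is kept, and the chiral ammonium ion shields one dienolate face to set the (R) quaternary carbon.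

Step 4 (key step)
Reactants: 8 ethyl (2Z)-3-[(1R)-1-acetyl-3-[2-(methoxycarbonyl)prop-2-en-1-yl]-2-methyl-4-oxocyclohex-2-en-1-yl]prop-2-enoate
Product: 10 (R)-bis-lactone (spiro δ-lactone plus fused α-methylene-δ-lactone; carbinol carbon as both epimers), via bis-carbinol diester 9 (not isolated)
Conditions: MeLi/CeCl3 (2.4 equiv MeCeCl2), THF, −78 °C, 1 h; warm to rt; sat. aq NH4Cl
Reagents that add atoms: methyllithium (delivered as MeCeCl2), [Li]C
Why: Imamoto organocerium 1,2-addition followed by twofold lactonisation (transesterification), in which non-basic MeCeCl2 adds to the two ketones far faster than to the two conjugated esters at −78 °C and, on warming, each tertiary cerium alkoxide closes a six-membered lactone on the ester held next to it (Z-enoate gives the spiro δ-lactone, acrylate gives the fused lactone); the (R) quaternary centre is untouched and the new carbinol centre is inconsequential because it is ionised in step 7.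

Step 5
Reactants: 11 methyl (R)-lactate
Product: 12 methyl (2R)-2-acetoxypropanoate
Conditions: Ac2O, pyridine, DMAP (cat.), CH2Cl2, 0 °C → rt
Reagents that add atoms: acetic anhydride, CC(=O)OC(C)=O
Why: DMAP-catalysed O-acylation leaves the C–O bond of the stereocentre intact, so the (R) configuration is retained.

Step 6
Reactants: 12 methyl (2R)-2-acetoxypropanoate
Product: 13 (5R)-4-hydroxy-5-methylfuran-2(5H)-one ((R)-5-methyltetronic acid)
Conditions: LiHMDS (2.2 equiv), THF, −78 → 0 °C; 1 M HCl
Reagents that add atoms: none
Why: Dieckmann (intramolecular Claisen) condensation of an α-acyloxy ester, in which the acetate enolate closes onto the neighbouring ester and the product is at once deprotonated to the tetronate, which protects C-5 from enolisation and keeps it (R).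

Step 7
Reactants: 10 (R)-bis-lactone; 13 (R)-5-methyltetronic acid
Product: 15 tetronic-acid-substituted acrylic acid (R spiro carbon; new S quaternary carbon; 5R), via allyl cation 14 (not isolated)
Conditions: 13 (1.5 equiv), TfOH (5 mol %), HFIP/CH2Cl2 1:4, −20 → 0 °C
Reagents that add atoms: none
Why: Proposed new method: Brønsted acid in ionising HFIP cleaves the tertiary allylic alkyl–oxygen bond of the fused lactone (AAL1) to give a tetra-alkyl allyl cation and the free acrylic acid, and the enol carbon C-3 of the tetronic acid attacks the terminus remote from the spiro centre (the other terminus is neopentyl) along the pseudo-axial trajectory anti to the pseudo-axial CMe2–O arm of the spiro-lactone, which sets the (S) methyl-bearing quaternary carbon, while O-alkylation, relactonisation and E1 proton loss are all reversible under the acid; the closest known reaction type is acid-catalysed SN1 allylic alkylation of cyclic 1,3-dicarbonyl compounds with tertiary allylic alcohols.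

Step 8
Reactants: 15 tetronic-acid-substituted acrylic acid
Product: 16 1,7-enyne acid (3-ethynyl-3-tert-alkyl-5-methylfuran-2,4-dione; new S centre)
Conditions: TMS-EBX (1.3 equiv), TBAF (2.3 equiv), THF, −78 °C, 30 min; 1 M HCl
Reagents that add atoms: 1-[(trimethylsilyl)ethynyl]-1,2-benziodoxol-3(1H)-one (TMS-EBX), C[Si](C)(C)C#CI1OC(=O)c2ccccc12
Why: Electrophilic alkynylation with a hypervalent iodine reagent (conjugate addition, α-elimination, 1,2-hydride shift), in which the slim sp-carbon electrophile tolerates the neighbouring quaternary carbon and approaches the planar tetronate on the face anti to the C-5 methyl group, fixing the (S) centre with ethynyl trans to that methyl.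

Step 9
Reactants: 16 1,7-enyne acid
Product: 17 penicianstinoid C
Conditions: Pd2(dba)3·CHCl3 (5 mol %), P(o-tol)3 (20 mol %), AcOH (2 equiv), Et3SiH (5 equiv), toluene, rt
Reagents that add atoms: none
Why: Trost-type Pd–H reductive cyclisation of a 1,7-enyne, in which Markovnikov hydropalladation puts Pd on the internal alkyne carbon, 6-exo syn-carbopalladation of the 1,1-disubstituted acrylic acid gives a neopentyl CH2–Pd without β-hydrogen that the silane reduces to the methyl group, and the chair-like transition state (angular methyl axial, CH2–Pd arm in the plane of the vinyl–Pd bond and hence pseudo-equatorial) places CO2H pseudo-axial on the face opposite the angular methyl, giving the (R) acid-bearing carbon.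

## Compound list

1 | pentane-2,4-dione | CC(=O)CC(C)=O | starting material
2 | but-3-en-2-one (methyl vinyl ketone) | C=CC(C)=O | starting material
3 | 3-acetylheptane-2,6-dione | CC(=O)CCC(C(C)=O)C(C)=O | intermediate
4 | rac-4-acetyl-3-methylcyclohex-2-en-1-one | CC(=O)C1CCC(=O)C=C1C | intermediate
5 | methyl 2-(bromomethyl)prop-2-enoate | C=C(CBr)C(=O)OC | starting material
6 | rac-methyl 2-[(3-acetyl-2-methyl-6-oxocyclohex-1-en-1-yl)methyl]prop-2-enoate | C=C(CC1=C(C)C(C(C)=O)CCC1=O)C(=O)OC | intermediate
7 | ethyl (Z)-3-iodoprop-2-enoate | CCOC(=O)/C=C\I | starting material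
8 | ethyl (2Z)-3-[(1R)-1-acetyl-3-[2-(methoxycarbonyl)prop-2-en-1-yl]-2-methyl-4-oxocyclohex-2-en-1-yl]prop-2-enoate | C=C(CC1=C(C)[C@](C(C)=O)(/C=C\C(=O)OCC)CCC1=O)C(=O)OC | intermediate
9 | ethyl (2Z)-3-[(1R)-4-hydroxy-1-(2-hydroxypropan-2-yl)-3-[2-(methoxycarbonyl)prop-2-en-1-yl]-2,4-dimethylcyclohex-2-en-1-yl]prop-2-enoate (present as its cerium alkoxide; C-4 both epimers) | C=C(CC1=C(C)[C@](C(C)(C)O)(/C=C\C(=O)OCC)CCC1(C)O)C(=O)OC | intermediate
10 | bis-lactone: 5,8a-dimethyl-3-methylidene-3,4,6,7,8,8a-hexahydro-2H-chromen-2-one whose C-6 is the (R) spiro carbon C-5′ of a 6′,6′-dimethyl-5′,6′-dihydro-2′H-pyran-2′-one (C-8a both epimers) | C=C1CC2=C(C)[C@]3(C=CC(=O)OC3(C)C)CCC2(C)OC1=O | intermediate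
11 | methyl (R)-lactate | C[C@@H](O)C(=O)OC | starting material
12 | methyl (2R)-2-acetoxypropanoate | CC(=O)O[C@H](C)C(=O)OC | intermediate
13 | (5R)-4-hydroxy-5-methylfuran-2(5H)-one | C[C@H]1OC(=O)C=C1O | intermediate
14 | ring-B tetra-alkyl allyl cation carrying the (R) spiro δ-lactone and the CH2C(=CH2)CO2H arm | C=C(C(=O)O)CC1=C(C)[C@]2(C=CC(=O)OC2(C)C)CC[C+]1C | intermediate
15 | 2-substituted acrylic acid: cyclohexene with the (R) spiro δ-lactone; the (S) quaternary carbon bears CH3 and C-3 of (5R)-4-hydroxy-5-methylfuran-2(5H)-one (trans to the CMe2–O arm); the alkene carbon bears CH2C(=CH2)CO2H | C=C(C(=O)O)CC1=C(C)[C@]2(C=CC(=O)OC2(C)C)CC[C@]1(C)C3=C(O)[C@@H](C)OC3=O | intermediate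
16 | as 15, but the heterocycle is a (3S,5R)-3-ethynyl-5-methylfuran-2,4-dione (ethynyl trans to 5-CH3) | C=C(C(=O)O)CC1=C(C)[C@]2(C=CC(=O)OC2(C)C)CC[C@]1(C)[C@]3(C#C)C(=O)O[C@H](C)C3=O | intermediate
17 | penicianstinoid C | C=C1[C@](C)(C(=O)O)CC2=C(C)[C@]3(C=CC(=O)OC3(C)C)CC[C@]2(C)[C@@]12C(=O)O[C@H](C)C2=O | target

## Step count and risks

Total step count: 9. Longest linear sequence: 7 (steps 1–4 and 7–9).

**Step 3.** The risks are C-versus-C regiochemistry of the ambident dienolate, loss of Z geometry through HI elimination to propiolate, and the level of ee.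
The fallback sets out from 3 (isolated this time) and rejoins the route at 8.
- The only acidic site of 3, the β-diketone C–H, is vinylated with 7 (Cs2CO3, DMF, 0 °C). This gives the achiral, prochiral vinylated triketone F1, so the regiochemical question disappears.
- A proline-catalysed desymmetrising aldol condensation of Hajos–Parrish type lets the side-chain ketone select one of the two enantiotopic acetyl groups. It uses the proline enantiomer that gives the (R)-configured spiro-precursor enone F2.
- Classical thermodynamic dienolate alkylation at the α-carbon (KOt-Bu, then 5) delivers 8.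

**Step 7.** The intermolecular tert-alkylation of a weakly nucleophilic enol may lose to E1 diene formation or to O-alkylation.
The fallback sets out from 10 and 12 and rejoins the route at 15. It uses a far stronger acyclic π-nucleophile and builds ring D afterwards.
- Compound 12 is O-silylated (LDA with TBSCl internal quench, THF, −100 °C) to the ketene silyl acetal F3.
- F3 captures the cation from 10 under TBSOTf catalysis (CH2Cl2, −78 °C, Mukaiyama-type SN1 alkylation). After mild acidic work-up this gives the lactate ester acid F4.
- A Dieckmann closure (LiHMDS, 3.2 equiv, −78 °C) converts F4 into 15.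

**Step 9.** Hydropalladation regiochemistry and insertion between two quaternary carbons are both demanding, and simple reduction of the acrylic acid competes.
The fallback sets out from 16 and rejoins the route at 17.
- Palladium is placed on the correct carbon by oxidative addition instead of hydropalladation.
- Mo-catalysed α-selective hydrostannation followed by iodinolysis gives the 2-iodoalkene F5.
- An intramolecular reductive Heck cyclisation (Pd(OAc)2, PPh3, HCO2Na, DMF, 60 °C) closes ring A by the same 6-exo insertion and formate reduces the neopentyl palladium species.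

## Further compounds

F1 | step 3 | ethyl (2Z)-4,4-diacetyl-7-oxooct-2-enoate | CCOC(=O)/C=C\C(CCC(C)=O)(C(C)=O)C(C)=O
F2 | step 3 | ethyl (2Z)-3-[(1R)-1-acetyl-2-methyl-4-oxocyclohex-2-en-1-yl]prop-2-enoate | CCOC(=O)/C=C\[C@]1(C(C)=O)CCC(=O)C=C1C
F3 | step 7 | methyl (2R)-2-{[1-(tert-butyldimethylsilyloxy)ethenyl]oxy}propanoate | C=C(O[Si](C)(C)C(C)(C)C)O[C@H](C)C(=O)OC
F4 | step 7 | as 15, but the quaternary carbon bears CH2C(=O)O–(R)-CH(CH3)CO2CH3 in place of the tetronic acid (same spatial arrangement) | C=C(C(=O)O)CC1=C(C)[C@]2(C=CC(=O)OC2(C)C)CC[C@]1(C)CC(=O)O[C@H](C)C(=O)OC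
F5 | step 9 | as 16, but with a 1-iodoethenyl group in place of ethynyl | C=C(C(=O)O)CC1=C(C)[C@]2(C=CC(=O)OC2(C)C)CC[C@]1(C)[C@]3(C(I)=C)C(=O)O[C@H](C)C3=O
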